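**Retrosynthetic overview**

1. Target 41 ⇐ triol 38 by oxidative lactonisation (γ-lactone O6–C12 closed last), after tigloylation of C8–OH and global desilylation of macrocycle 34.
2. 34 ⇐ acyclic 32 by a nickel-catalysed reductive alkyne–epoxide macrocyclisation that forms C9–C10. The enabling feature is the ring segment C8(O)–C9H2–C10(=C14H2): C8 carries oxygen and C10 carries the exocyclic methylene, so C8–C9 can be a temporary terminal oxirane (a ring absent from the target) and C10≡C14 a terminal alkyne. One operation then closes the ten-membered carbocycle, creates the C10=C14 methylene and frees C8–OH with its configuration intact.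
3. 32 ⇐ enal 14 + N-acyl thiazolidinethione 21 by a Crimmins syn aldol (C6–C7). C9 enters as ClCH2Li, C8 is set by Evans–Saksena 1,3-anti reduction, and the C4–C5 oxirane by C6–OH-directed epoxidation.
4. 14 ⇐ acetal-enal 3 by Still–Gennari olefination, Sharpless epoxidation (C2–C3 oxirane) and Felkin alkynylation (C1, C10≡C14); 21 ⇐ 2-methylidenepropane-1,3-diol.
5. Ring order: C2–C3 oxirane, C4–C5 oxirane, temporary C8–C9 oxirane, ten-membered carbocycle, γ-lactone.

Key step: step 20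

Remark: the ester is read as the tiglate ((E)-2-methylbut-2-enoate). Locants C1–C15 are germacrane locants (ring C1–C10, C11–C13 lactone/methylene carbons on C7, C14 methylene on C10, C15 methyl on C4). Descriptors given with them are the CIP descriptors of the compound named; the target is (1S,2S,3S,4S,5R,6S,7R,8R).

**Route**

Step 1
Reactants: 1 2,2-dimethoxyacetaldehyde; 2 2-(triphenyl-λ5-phosphanylidene)propanal
Product: 3 (2E)-4,4-dimethoxy-2-methylbut-2-enal
Conditions: CH2Cl2, 23 °C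
Reagents that add atoms: none
Why: Wittig olefination with a formyl-stabilised ylide, which attacks only the more electrophilic aldehyde 1 and should give the (E)-trisubstituted enal under stabilised-ylide control.

Step 2
Reactants: 3 (2E)-4,4-dimethoxy-2-methylbut-2-enal; 4 methyl 2-[bis(2,2,2-trifluoroethoxy)phosphoryl]acetate
Product: 6 methyl (2Z,4E)-6,6-dimethoxy-4-methylhexa-2,4-dienoate, via potassium phosphonate carbanion 5 (not isolated)
Conditions: KN(SiMe3)2, 18-crown-6, THF, −78 °C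
Reagents that add atoms: none
Why: Still–Gennari variant of the Horner–Wadsworth–Emmons reaction, in which fast elimination from the kinetic adduct of the electron-poor phosphonate should set the (2Z)-alkene while the (4E)-alkene is untouched.

Step 3
Reactants: 6 methyl (2Z,4E)-6,6-dimethoxy-4-methylhexa-2,4-dienoate
Product: 7 (2Z,4E)-6,6-dimethoxy-4-methylhexa-2,4-dien-1-ol
Conditions: i-Bu2AlH, CH2Cl2, −78 °C
Reagents that add atoms: none
Why: 1,2-reduction of the conjugated ester by i-Bu2AlH at low temperature should give the allylic alcohol without touching the acetal or either alkene geometry.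

Step 4
Reactants: 7 (2Z,4E)-6,6-dimethoxy-4-methylhexa-2,4-dien-1-ol
Product: 8 [(2S,3R)-3-[(2E)-4,4-dimethoxybut-2-en-2-yl]oxiran-2-yl]methanol
Conditions: Ti(Oi-Pr)4 (20 mol %), L-(+)-diethyl tartrate (24 mol %), t-BuOOH, 4 Å sieves, CH2Cl2, −20 °C
Reagents that add atoms: tert-butyl hydroperoxide, CC(C)(C)OO
Why: Sharpless asymmetric epoxidation, in which the L-(+)-tartrate titanium complex should deliver oxygen to the face that gives the (2S,3R)-cis-oxirane (C2, C3), and only the allylic C2=C3 alkene reacts because C4=C5 has no directing hydroxyl.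

Step 5
Reactants: 8 [(2S,3R)-3-[(2E)-4,4-dimethoxybut-2-en-2-yl]oxiran-2-yl]methanol
Product: 9 (2R,3R)-3-[(2E)-4,4-dimethoxybut-2-en-2-yl]oxirane-2-carbaldehyde
Conditions: Dess–Martin periodinane, NaHCO3, CH2Cl2, 0 °C
Reagents that add atoms: none
Why: Buffered Dess–Martin oxidation should convert the primary epoxy alcohol into the cis-epoxy aldehyde without epimerisation at C2.

Step 6
Reactants: 9 (2R,3R)-3-[(2E)-4,4-dimethoxybut-2-en-2-yl]oxirane-2-carbaldehyde; 10 ethynyl(trimethyl)silane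
Product: 12 (1S)-1-[(2S,3R)-3-[(2E)-4,4-dimethoxybut-2-en-2-yl]oxiran-2-yl]-3-(trimethylsilyl)prop-2-yn-1-ol, via lithium (trimethylsilyl)acetylide 11 (not isolated)
Conditions: 10, n-BuLi, THF, −78 °C; then 9, −78 °C; H2O
Reagents that add atoms: none
Why: 1,2-addition of a lithium acetylide to an α,β-epoxy aldehyde under Felkin–Anh (Cornforth) control, in which the C2–O bond lies anti to the nucleophile and H2 sits on the attack trajectory, should give the (1S) carbinol (C1–OH erythro to the oxirane oxygen).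

Step 7
Reactants: 12 (1S)-1-[(2S,3R)-3-[(2E)-4,4-dimethoxybut-2-en-2-yl]oxiran-2-yl]-3-(trimethylsilyl)prop-2-yn-1-ol
Product: 13 triethyl{[(1S)-1-[(2R,3R)-3-[(2E)-4,4-dimethoxybut-2-en-2-yl]oxiran-2-yl]-3-(trimethylsilyl)prop-2-yn-1-yl]oxy}silane
Conditions: Et3SiCl, imidazole, DMF, 0 °C
Reagents that add atoms: chlorotriethylsilane, CC[Si](Cl)(CC)CC
Why: Imidazole-mediated silylation of the secondary propargylic alcohol is a standard protection that leaves all other groups untouched.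

Step 8
Reactants: 13 triethyl{[(1S)-1-[(2R,3R)-3-[(2E)-4,4-dimethoxybut-2-en-2-yl]oxiran-2-yl]-3-(trimethylsilyl)prop-2-yn-1-yl]oxy}silane
Product: 14 (2E)-3-[(2R,3R)-3-[(1S)-1-(triethylsilyloxy)-3-(trimethylsilyl)prop-2-yn-1-yl]oxiran-2-yl]but-2-enal
Conditions: pyridinium p-toluenesulfonate (cat.), acetone/H2O, 0 → 23 °C
Reagents that add atoms: water, O
Why: Mild acid hydrolysis of an allylic dimethyl acetal, which ionises through an allyl-stabilised oxocarbenium ion and should be cleaved well before the oxirane, the silyl ether or the C-silyl alkyne react.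

Step 9
Reactants: 15 2-methylidenepropane-1,3-diol
Product: 16 2-({[tert-butyl(dimethyl)silyl]oxy}methyl)prop-2-en-1-ol
Conditions: NaH (1 equiv), THF; then t-BuMe2SiCl (1 equiv), 0 → 23 °C
Reagents that add atoms: tert-butyl(chloro)dimethylsilane, CC(C)(C)[Si](C)(C)Cl
Why: Monosilylation of a symmetrical diol through its sparingly soluble monosodium alkoxide should stop cleanly at the mono-ether.

Step 10
Reactants: 16 2-({[tert-butyl(dimethyl)silyl]oxy}methyl)prop-2-en-1-ol
Product: 17 {[2-(bromomethyl)prop-2-en-1-yl]oxy}(tert-butyl)dimethylsilane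
Conditions: CBr4, PPh3, CH2Cl2, 0 °C
Reagents that add atoms: tetrabromomethane, BrC(Br)(Br)Br
Why: Appel bromination of a primary allylic alcohol under neutral conditions that a silyl ether tolerates.

Step 11
Reactants: 17 {[2-(bromomethyl)prop-2-en-1-yl]oxy}(tert-butyl)dimethylsilane
Product: 19 3-({[tert-butyl(dimethyl)silyl]oxy}methyl)but-3-enoic acid, via allylmagnesium bromide 18 (not isolated)
Conditions: Mg, THF, 0 °C (slow addition); CO2, −40 → 0 °C; aq. citric acid
Reagents that add atoms: carbon dioxide, O=C=O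
Why: Carboxylation of an allylic Grignard reagent whose two CH2 termini are equivalent, so that α- and γ-attack on CO2 give the same acid.

Step 12
Reactants: 19 3-({[tert-butyl(dimethyl)silyl]oxy}methyl)but-3-enoic acid; 20 (4S)-4-benzyl-1,3-thiazolidine-2-thione
Product: 21 1-[(4S)-4-benzyl-2-thioxo-1,3-thiazolidin-3-yl]-3-({[tert-butyl(dimethyl)silyl]oxy}methyl)but-3-en-1-one
Conditions: EDC·HCl, DMAP (cat.), CH2Cl2, 0 → 23 °C
Reagents that add atoms: none
Why: Carbodiimide-mediated (Steglich-type) N-acylation of the thiazolidinethione auxiliary by the free acid.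

Step 13
Reactants: 21 1-[(4S)-4-benzyl-2-thioxo-1,3-thiazolidin-3-yl]-3-({[tert-butyl(dimethyl)silyl]oxy}methyl)but-3-en-1-one; 14 (2E)-3-[(2R,3R)-3-[(1S)-1-(triethylsilyloxy)-3-(trimethylsilyl)prop-2-yn-1-yl]oxiran-2-yl]but-2-enal
Product: 23 syn-aldol adduct (1S,2R,3R,4E,6R,7S): N-acyl-(4S)-4-benzylthiazolidine-2-thione at C8 with C6–OH, C7–C(=CH2)CH2OSiMe2t-Bu, C4=C5 alkene, C2–C3 cis-oxirane, C1–OSiEt3 and C14-silylated alkyne, via chlorotitanium dienolate 22 (not isolated)
Conditions: TiCl4 (1.05 equiv), i-Pr2NEt (1.1 equiv), N-methylpyrrolidinone (1.1 equiv), CH2Cl2, 0 °C; then 14, −78 °C; aq. NH4Cl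
Reagents that add atoms: none
Why: Crimmins titanium-enolate aldol in its "Evans syn" mode, in which the (Z)-dienolate reacts at its α-carbon (C7) through a non-chelated chair Zimmerman–Traxler transition state and the (4S)-benzyl auxiliary shields one enolate face, so that C6 and C7 should be set syn as (6R,7S) by reagent control.

Step 14
Reactants: 23 syn-aldol adduct (1S,2R,3R,4E,6R,7S)
Product: 24 Weinreb amide (1S,2R,3R,4E,6R,7S): C8 N-methoxy-N-methylamide, otherwise as 23
Conditions: MeNH(OMe)·HCl, imidazole, CH2Cl2, 23 °C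
Reagents that add atoms: N,O-dimethylhydroxylamine hydrochloride, Cl.CNOC
Why: Aminolysis of the activated N-acyl thiazolidinethione gives the Weinreb amide without any Lewis acid and releases the auxiliary for recovery.

Step 15
Reactants: 24 Weinreb amide (1S,2R,3R,4E,6R,7S)
Product: 25 4,5-epoxy Weinreb amide (1S,2R,3S,4S,5R,6S,7S)
Conditions: m-CPBA, NaHCO3, CH2Cl2, −20 → 0 °C
Reagents that add atoms: 3-chloroperoxybenzoic acid, OOC(=O)c1cccc(Cl)c1
Why: Hydroxyl-directed (Henbest) epoxidation, in which A1,3 strain between the C15 methyl (cis to C6) and C6 holds H6 in the alkene plane and the hydrogen-bonded peracid is delivered syn to C6–OH, should give the threo (4S,5R)-oxirane, the trisubstituted alkene reacting faster than the 1,1-disubstituted C11=C13 alkene.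

Step 16
Reactants: 25 4,5-epoxy Weinreb amide (1S,2R,3S,4S,5R,6S,7S); 26 chloro(iodo)methane
Product: 28 chloromethyl ketone (1S,2R,3S,4S,5R,6S,7S): C8 ketone bearing C9H2Cl, otherwise as 25, via chloromethyllithium 27 (not isolated)
Conditions: 26, MeLi·LiBr, THF, −78 °C; AcOH, −78 °C
Reagents that add atoms: none
Why: Chemoselective addition of chloromethyllithium, generated by lithium–iodine exchange in the presence of the substrate, to the Weinreb amide, whose chelated tetrahedral intermediate prevents over-addition and should give the α-chloro ketone on cold acidic quench.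

Step 17
Reactants: 28 chloromethyl ketone (1S,2R,3S,4S,5R,6S,7S)
Product: 29 anti-1,3-diol chlorohydrin (1S,2R,3S,4S,5R,6S,7S,8S): C6–OH, C8–OH, C9H2Cl
Conditions: Me4NBH(OAc)3, MeCN/AcOH, −35 °C
Reagents that add atoms: none
Why: Evans–Saksena reduction, in which the C6 hydroxyl binds boron and delivers hydride intramolecularly through a chair transition state, should set C8 1,3-anti to C6–OH.

Step 18
Reactants: 29 anti-1,3-diol chlorohydrin (1S,2R,3S,4S,5R,6S,7S,8S)
Product: 31 tris-oxirane alkynol (1S,2R,3S,4S,5R,6S,7S,8S): terminal C8–C9 oxirane, free C6–OH, terminal alkyne, via C-silylated oxirane 30 (not isolated)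
Conditions: K2CO3, MeOH, 0 → 23 °C
Reagents that add atoms: none
Why: Base-induced 3-exo-tet Williamson closure of the chlorohydrin (C8 retained, its C–O bond is untouched) followed by methanolytic C-desilylation of the alkyne, while the 5-endo attack of C6–OH on the new oxirane is disfavoured.

Step 19
Reactants: 31 tris-oxirane alkynol (1S,2R,3S,4S,5R,6S,7S,8S)
Product: 32 seco-precursor (1S,2R,3S,4S,5R,6S,7R,8S): C1–OSiEt3, C6–OSiEt3, C12–OSiMe2t-Bu, C2–C3, C4–C5 and C8–C9 oxiranes, C10≡C14 terminal alkyne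
Conditions: Et3SiOTf, 2,6-lutidine, CH2Cl2, −78 °C
Reagents that add atoms: triethylsilyl trifluoromethanesulfonate, CC[Si](CC)(CC)OS(=O)(=O)C(F)(F)F
Why: Silyl triflate with a hindered pyridine base silylates the hindered C6 alcohol at low temperature, where the three oxiranes should survive.

Step 20
Reactants: 32 seco-precursor (1S,2R,3S,4S,5R,6S,7R,8S)
Product: 34 macrocycle (1S,2R,3S,4S,5R,6S,7R,8R): ten-membered carbocycle with C8–OH, C10=C14H2, C1–OSiEt3, C6–OSiEt3, C7–C(=CH2)CH2OSiMe2t-Bu and both internal oxiranes, via macrocyclic diethylborinate 33 (not isolated)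
Conditions: Ni(cod)2 (20 mol %), PBu3 (40 mol %), Et3B (3 equiv), THF, 23 °C, 32 added over 12 h to 0.004 M; aq. NaHCO3
Reagents that add atoms: none
Why: Proposed new method: zerovalent nickel carrying PBu3 and the C10≡C14 alkyne opens the Et3B-activated terminal oxirane at its unhindered CH2 (C9) and joins C9 to the internal alkyne carbon C10 by syn carbonickelation, after which ethyl transfer from boron, β-hydride elimination (ethene) and C14–H reductive elimination release the homoallylic alcohol as its diethylborinate 33 and return the catalyst. The closest known reaction type is the nickel-catalysed reductive coupling of alkynes with epoxides, established intermolecularly and for five- and six-membered rings (and, for ynals, for macrocycles); the medium ring and the terminal alkyne are the new elements. The ten-membered carbocycle closes in the exo-dig mode at the alkyne with endo opening of the oxirane at C9. No stereocentre is created: C8 keeps its configuration because its C–O bond is never broken, and the 1,1-disubstituted C10=C14 alkene has no geometry. The step needs bond formation at C10 and not at C14, which should be secured because the C14 mode would give an eleven-membered ring with an (E)-endocyclic alkene and because nickel prefers the unhindered terminal carbon; it needs reaction of the terminal oxirane only, which should be secured because the cis-disubstituted C2–C3 and trisubstituted C4–C5 oxiranes resist SN2-type opening; and it needs cyclisation over oligomerisation, which high dilution and the chain fold imposed by the two oxiranes and the C6/C7/C8 substituents should favour.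

Step 21
Reactants: 34 macrocycle (1S,2R,3S,4S,5R,6S,7R,8R); 35 (2E)-2-methylbut-2-enoic acid (tiglic acid)
Product: 37 C8 tiglate of 34 (1S,2R,3S,4S,5R,6S,7R,8R), via tigloyl trichlorobenzoyl anhydride 36 (not isolated)
Conditions: 35, 2,4,6-trichlorobenzoyl chloride, Et3N, toluene, 23 °C; then 34, DMAP, 23 °C
Reagents that add atoms: none
Why: Yamaguchi esterification, in which DMAP attacks the mixed anhydride at the less hindered tigloyl carbonyl and the acylpyridinium acylates the only free hydroxyl (C8–OH) without E/Z isomerisation.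

Step 22
Reactants: 37 C8 tiglate of 34
Product: 38 triol (1S,2S,3S,4S,5R,6S,7S,8R): C1–OH, C6–OH, C12–OH, C8 tiglate
Conditions: HF·pyridine, pyridine, THF, 0 → 23 °C
Reagents that add atoms: none
Why: Pyridine-buffered HF·pyridine removes the two triethylsilyl ethers and the primary tert-butyldimethylsilyl ether under conditions that epoxides and the enoate should tolerate.

Step 23
Reactants: 38 triol (1S,2S,3S,4S,5R,6S,7S,8R)
Product: 41 target (1S,2S,3S,4S,5R,6S,7R,8R), via enal 39 (not isolated), via lactol 40 (not isolated)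
Conditions: TEMPO (20 mol %), PhI(OAc)2 (2.5 equiv), CH2Cl2, 23 °C
Reagents that add atoms: none
Why: TEMPO/PhI(OAc)2 oxidative lactonisation, in which the oxoammonium salt oxidises the primary allylic C12 alcohol selectively, C6–OH closes the five-membered lactol and this is oxidised on to the α-methylene-γ-butyrolactone, the secondary C1–OH reacting much more slowly.

**Compound list**

1 | 2,2-dimethoxyacetaldehyde | COC(OC)C=O | starting material
2 | 2-(triphenyl-λ5-phosphanylidene)propanal | CC(C=O)=P(c1ccccc1)(c1ccccc1)c1ccccc1 | starting material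
3 | (2E)-4,4-dimethoxy-2-methylbut-2-enal | COC(OC)/C=C(\C)C=O | intermediate
4 | methyl 2-[bis(2,2,2-trifluoroethoxy)phosphoryl]acetate | COC(=O)CP(=O)(OCC(F)(F)F)OCC(F)(F)F | starting material
5 | potassium carbanion of 4 | [K+].COC(=O)[CH-]P(=O)(OCC(F)(F)F)OCC(F)(F)F | intermediate
6 | methyl (2Z,4E)-6,6-dimethoxy-4-methylhexa-2,4-dienoate | COC(=O)/C=C\C(C)=C\C(OC)OC | intermediate
7 | (2Z,4E)-6,6-dimethoxy-4-methylhexa-2,4-dien-1-ol | OC/C=C\C(C)=C\C(OC)OC | intermediate
8 | [(2S,3R)-3-[(2E)-4,4-dimethoxybut-2-en-2-yl]oxiran-2-yl]methanol | OC[C@@H]1O[C@@H]1/C(C)=C/C(OC)OC | intermediate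
9 | (2R,3R)-3-[(2E)-4,4-dimethoxybut-2-en-2-yl]oxirane-2-carbaldehyde | O=C[C@@H]1O[C@@H]1/C(C)=C/C(OC)OC | intermediate
10 | ethynyl(trimethyl)silane | C#C[Si](C)(C)C | starting material
11 | lithium (trimethylsilyl)acetylide | [Li]C#C[Si](C)(C)C | intermediate
12 | (1S)-1-[(2S,3R)-3-[(2E)-4,4-dimethoxybut-2-en-2-yl]oxiran-2-yl]-3-(trimethylsilyl)prop-2-yn-1-ol | C[Si](C)(C)C#C[C@H](O)[C@@H]1O[C@@H]1/C(C)=C/C(OC)OC | intermediate
13 | triethylsilyl ether of 12, (1S; oxirane 2R,3R) | C[Si](C)(C)C#C[C@H](O[Si](CC)(CC)CC)[C@@H]1O[C@@H]1/C(C)=C/C(OC)OC | intermediate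
14 | (2E)-3-[(2R,3R)-3-[(1S)-1-(triethylsilyloxy)-3-(trimethylsilyl)prop-2-yn-1-yl]oxiran-2-yl]but-2-enal | C[Si](C)(C)C#C[C@H](O[Si](CC)(CC)CC)[C@@H]1O[C@@H]1/C(C)=C/C=O | intermediate
15 | 2-methylidenepropane-1,3-diol | C=C(CO)CO | starting material
16 | 2-({[tert-butyl(dimethyl)silyl]oxy}methyl)prop-2-en-1-ol | C=C(CO)CO[Si](C)(C)C(C)(C)C | intermediate
17 | {[2-(bromomethyl)prop-2-en-1-yl]oxy}(tert-butyl)dimethylsilane | C=C(CBr)CO[Si](C)(C)C(C)(C)C | intermediate
18 | [2-({[tert-butyl(dimethyl)silyl]oxy}methyl)prop-2-en-1-yl]magnesium bromide | C=C(C[Mg]Br)CO[Si](C)(C)C(C)(C)C | intermediate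
19 | 3-({[tert-butyl(dimethyl)silyl]oxy}methyl)but-3-enoic acid | C=C(CC(=O)O)CO[Si](C)(C)C(C)(C)C | intermediate
20 | (4S)-4-benzyl-1,3-thiazolidine-2-thione | S=C1N[C@@H](Cc2ccccc2)CS1 | starting material
21 | 1-[(4S)-4-benzyl-2-thioxo-1,3-thiazolidin-3-yl]-3-({[tert-butyl(dimethyl)silyl]oxy}methyl)but-3-en-1-one | C=C(CO[Si](C)(C)C(C)(C)C)CC(=O)N1C(=S)SC[C@@H]1Cc1ccccc1 | intermediate
22 | (Z)-trichlorotitanium dienolate of 21 | C=C(CO[Si](C)(C)C(C)(C)C)/C=C(\O[Ti](Cl)(Cl)Cl)N1C(=S)SC[C@@H]1Cc1ccccc1 | intermediate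
23 | syn-aldol adduct (1S,2R,3R,4E,6R,7S), auxiliary 4S | C[Si](C)(C)C#C[C@H](O[Si](CC)(CC)CC)[C@@H]1O[C@@H]1/C(C)=C/[C@@H](O)[C@H](C(=C)CO[Si](C)(C)C(C)(C)C)C(=O)N1C(=S)SC[C@@H]1Cc1ccccc1 | intermediate
24 | Weinreb amide (1S,2R,3R,4E,6R,7S) | C[Si](C)(C)C#C[C@H](O[Si](CC)(CC)CC)[C@@H]1O[C@@H]1/C(C)=C/[C@@H](O)[C@H](C(=C)CO[Si](C)(C)C(C)(C)C)C(=O)N(C)OC | intermediate
25 | 4,5-epoxy Weinreb amide (1S,2R,3S,4S,5R,6S,7S) | C[Si](C)(C)C#C[C@H](O[Si](CC)(CC)CC)[C@@H]1O[C@@H]1[C@@]1(C)O[C@@H]1[C@@H](O)[C@H](C(=C)CO[Si](C)(C)C(C)(C)C)C(=O)N(C)OC | intermediate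
26 | chloro(iodo)methane | ClCI | starting material
27 | chloromethyllithium | [Li]CCl | intermediate
28 | chloromethyl ketone (1S,2R,3S,4S,5R,6S,7S) | C[Si](C)(C)C#C[C@H](O[Si](CC)(CC)CC)[C@@H]1O[C@@H]1[C@@]1(C)O[C@@H]1[C@@H](O)[C@H](C(=C)CO[Si](C)(C)C(C)(C)C)C(=O)CCl | intermediate
29 | anti-1,3-diol chlorohydrin (1S,2R,3S,4S,5R,6S,7S,8S) | C[Si](C)(C)C#C[C@H](O[Si](CC)(CC)CC)[C@@H]1O[C@@H]1[C@@]1(C)O[C@@H]1[C@@H](O)[C@H](C(=C)CO[Si](C)(C)C(C)(C)C)[C@H](O)CCl | intermediate
30 | C14-silylated tris-oxirane alkynol (1S,2R,3S,4S,5R,6S,7S,8S) | C[Si](C)(C)C#C[C@H](O[Si](CC)(CC)CC)[C@@H]1O[C@@H]1[C@@]1(C)O[C@@H]1[C@@H](O)[C@H](C(=C)CO[Si](C)(C)C(C)(C)C)[C@H]1CO1 | intermediate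
31 | tris-oxirane alkynol (1S,2R,3S,4S,5R,6S,7S,8S) | C#C[C@H](O[Si](CC)(CC)CC)[C@@H]1O[C@@H]1[C@@]1(C)O[C@@H]1[C@@H](O)[C@H](C(=C)CO[Si](C)(C)C(C)(C)C)[C@H]1CO1 | intermediate
32 | seco-precursor (1S,2R,3S,4S,5R,6S,7R,8S) | C#C[C@H](O[Si](CC)(CC)CC)[C@@H]1O[C@@H]1[C@@]1(C)O[C@@H]1[C@@H](O[Si](CC)(CC)CC)[C@H](C(=C)CO[Si](C)(C)C(C)(C)C)[C@H]1CO1 | intermediate
33 | C8 O-diethylborinate of macrocycle 34 | C=C(CO[Si](C)(C)C(C)(C)C)[C@@H]1[C@H](OB(CC)CC)CC(=C)[C@H](O[Si](CC)(CC)CC)[C@@H]2O[C@@H]2[C@@]2(C)O[C@@H]2[C@H]1O[Si](CC)(CC)CC | intermediate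
34 | macrocycle (1S,2R,3S,4S,5R,6S,7R,8R), C8–OH | C=C(CO[Si](C)(C)C(C)(C)C)[C@@H]1[C@H](O)CC(=C)[C@H](O[Si](CC)(CC)CC)[C@@H]2O[C@@H]2[C@@]2(C)O[C@@H]2[C@H]1O[Si](CC)(CC)CC | intermediate
35 | (2E)-2-methylbut-2-enoic acid (tiglic acid) | C/C=C(\C)C(=O)O | starting material
36 | (2E)-2-methylbut-2-enoic 2,4,6-trichlorobenzoic anhydride | C/C=C(\C)C(=O)OC(=O)c1c(Cl)cc(Cl)cc1Cl | intermediate
37 | C8 tiglate of 34 (1S,2R,3S,4S,5R,6S,7R,8R) | C=C(CO[Si](C)(C)C(C)(C)C)[C@@H]1[C@H](OC(=O)/C(C)=C/C)CC(=C)[C@H](O[Si](CC)(CC)CC)[C@@H]2O[C@@H]2[C@@]2(C)O[C@@H]2[C@H]1O[Si](CC)(CC)CC | intermediate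
38 | triol tiglate (1S,2S,3S,4S,5R,6S,7S,8R) | C=C(CO)[C@@H]1[C@H](OC(=O)/C(C)=C/C)CC(=C)[C@H](O)[C@@H]2O[C@@H]2[C@@]2(C)O[C@@H]2[C@H]1O | intermediate
39 | C12 enal of 38 | C=C(C=O)[C@@H]1[C@H](OC(=O)/C(C)=C/C)CC(=C)[C@H](O)[C@@H]2O[C@@H]2[C@@]2(C)O[C@@H]2[C@H]1O | intermediate
40 | C12 lactol (mixture at C12) | C=C1C(O)O[C@H]2[C@H]1[C@H](OC(=O)/C(C)=C/C)CC(=C)[C@H](O)[C@@H]1O[C@@H]1[C@@]1(C)O[C@H]21 | intermediate
41 | CNP0164399.1, (1S,2S,3S,4S,5R,6S,7R,8R)-2,3:4,5-diepoxy-1-hydroxy-8-tigloyloxygermacra-10(14),11(13)-dien-12,6-olide | C=C1C(=O)O[C@H]2[C@H]1[C@H](OC(=O)/C(C)=C/C)CC(=C)[C@H](O)[C@@H]1O[C@@H]1[C@@]1(C)O[C@H]21 | target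

**Step count and risks**

Total steps: 23. Longest linear sequence: 19 (steps 1–8, then 13–23); the donor branch is steps 9–12.

Steps most likely to fail:

1. Step 20 (Proposed new method). The ring closure may lose to oligomerisation or alkyne cyclotrimerisation, bond formation may leak to the terminal alkyne carbon, or an internal oxirane may be opened. The fallback closes the same ring with known chemistry, an intramolecular Nozaki–Hiyama allylation by CrCl2 of a C8 aldehyde with a 2-(bromomethyl)allyl unit on C10, whose two CH2 termini are equivalent. It sets out from 25 and comes back at 34. Silylation of 25 (Et3SiOTf, 2,6-lutidine) gives the C6-triethylsilyl Weinreb amide F1. K2CO3 in MeOH removes the C-silyl group to give the terminal alkyne F2. Hydrostannation with Bu3SnH catalysed by Mo(CO)3(CNt-Bu)3 gives the internal vinylstannane F3, and I2 gives the vinyl iodide F4. Stille coupling with Bu3SnCH2OH and Pd(PPh3)4 gives the allylic alcohol F5. i-Bu2AlH at −78 °C reduces the Weinreb amide to the hydroxy aldehyde F6, and CBr4/PPh3 gives the bromo aldehyde F7. CrCl2 in THF at high dilution then closes the ring to 34, which is separated from its C8 epimer; that epimer can be taken on to 37 by Mitsunobu esterification with 35.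

2. Step 13. The chlorotitanium dienolate may open the alkenyl oxirane of 14, react at its γ-carbon, or add with poor facial control. The fallback is an Evans boron aldol with hydrolytic removal of the auxiliary; it sets out from 19 (with 14) and comes back at 24. Acid 19 is converted through its pivaloyl mixed anhydride and lithiated (4S)-4-benzyl-1,3-oxazolidin-2-one into the N-acyl oxazolidinone F8. Bu2BOTf and i-Pr2NEt, then 14 at −78 °C, give the syn-aldol imide F9. LiOH/H2O2 at 0 °C gives the β-hydroxy acid F10. EDC·HCl, 1-hydroxybenzotriazole and MeNH(OMe)·HCl then give 24.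

3. Step 6. Facial selectivity in the acetylide addition may be poor. The fallback replaces substrate control by reagent control; it sets out from the C1-epimeric mixture of 12 and comes back at 12. Dess–Martin oxidation gives the epoxy ynone F11. Noyori transfer hydrogenation with RuCl[(R,R)-TsDPEN](p-cymene) in i-PrOH, the alkyne acting as the π-substituent, should return the (1S) alcohol 12.

**Further compounds**

F1 | step 20 | C6-triethylsilyl ether of 25 | C[Si](C)(C)C#C[C@H](O[Si](CC)(CC)CC)[C@@H]1O[C@@H]1[C@@]1(C)O[C@@H]1[C@@H](O[Si](CC)(CC)CC)[C@H](C(=C)CO[Si](C)(C)C(C)(C)C)C(=O)N(C)OC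
F2 | step 20 | terminal alkyne from F1 | C#C[C@H](O[Si](CC)(CC)CC)[C@@H]1O[C@@H]1[C@@]1(C)O[C@@H]1[C@@H](O[Si](CC)(CC)CC)[C@H](C(=C)CO[Si](C)(C)C(C)(C)C)C(=O)N(C)OC
F3 | step 20 | C10 tributylstannyl alkene | C=C([Sn](CCCC)(CCCC)CCCC)[C@H](O[Si](CC)(CC)CC)[C@@H]1O[C@@H]1[C@@]1(C)O[C@@H]1[C@@H](O[Si](CC)(CC)CC)[C@H](C(=C)CO[Si](C)(C)C(C)(C)C)C(=O)N(C)OC
F4 | step 20 | C10 vinyl iodide | C=C(I)[C@H](O[Si](CC)(CC)CC)[C@@H]1O[C@@H]1[C@@]1(C)O[C@@H]1[C@@H](O[Si](CC)(CC)CC)[C@H](C(=C)CO[Si](C)(C)C(C)(C)C)C(=O)N(C)OC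
F5 | step 20 | C10 2-(hydroxymethyl)alkene Weinreb amide | C=C(CO)[C@H](O[Si](CC)(CC)CC)[C@@H]1O[C@@H]1[C@@]1(C)O[C@@H]1[C@@H](O[Si](CC)(CC)CC)[C@H](C(=C)CO[Si](C)(C)C(C)(C)C)C(=O)N(C)OC
F6 | step 20 | C8 aldehyde with allylic alcohol | C=C(CO)[C@H](O[Si](CC)(CC)CC)[C@@H]1O[C@@H]1[C@@]1(C)O[C@@H]1[C@@H](O[Si](CC)(CC)CC)[C@H](C(=C)CO[Si](C)(C)C(C)(C)C)C=O
F7 | step 20 | C8 aldehyde with allylic bromide | C=C(CBr)[C@H](O[Si](CC)(CC)CC)[C@@H]1O[C@@H]1[C@@]1(C)O[C@@H]1[C@@H](O[Si](CC)(CC)CC)[C@H](C(=C)CO[Si](C)(C)C(C)(C)C)C=O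
F8 | step 13 | (4S)-4-benzyl-3-[3-({[tert-butyl(dimethyl)silyl]oxy}methyl)but-3-enoyl]-1,3-oxazolidin-2-one | C=C(CO[Si](C)(C)C(C)(C)C)CC(=O)N1C(=O)OC[C@@H]1Cc1ccccc1
F9 | step 13 | syn-aldol N-acyl oxazolidinone | C[Si](C)(C)C#C[C@H](O[Si](CC)(CC)CC)[C@@H]1O[C@@H]1/C(C)=C/[C@@H](O)[C@H](C(=C)CO[Si](C)(C)C(C)(C)C)C(=O)N1C(=O)OC[C@@H]1Cc1ccccc1
F10 | step 13 | syn β-hydroxy acid | C[Si](C)(C)C#C[C@H](O[Si](CC)(CC)CC)[C@@H]1O[C@@H]1/C(C)=C/[C@@H](O)[C@H](C(=C)CO[Si](C)(C)C(C)(C)C)C(=O)O
F11 | step 6 | 1-[(2R,3R)-3-[(2E)-4,4-dimethoxybut-2-en-2-yl]oxiran-2-yl]-3-(trimethylsilyl)prop-2-yn-1-one | C[Si](C)(C)C#CC(=O)[C@@H]1O[C@@H]1/C(C)=C/C(OC)OC
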